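**Strategy.** Everything rests on cutting ring A at its C(OH)–C(CH3) and C(OCH3)–C(bridge) bonds. The adjacent C–CH3/C–OCH3 pair of ring A is then 1-methoxypropyne, and the other four carbons, with the CH2 link to ring B already attached, are the vinylketene hidden in a 2-substituted 3-alkoxycyclobut-2-enone. One thermal cascade therefore makes ring A as a phenol with the methoxy group para to the future butanoyl site, without any selective O-methylation on that ring. The precursor is the B–C diarylmethane, all five phenols capped as methoxymethyl ethers, whose ring B carries a CH2-bound 3-(methoxymethoxy)cyclobutenone. Global acetal cleavage and butanoylation of ring A's only free carbon finish the target.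

Key step: step 11

Remark on the chemistry (assumption): cyclobutane-1,3-dione (in practice its enol, 3-hydroxycyclobut-2-en-1-one) is taken as purchasable; 1-methoxypropyne is not assumed to be on sale and is made in step 10.

Remark on the precursor design: the enol oxygen of the cyclobutenone carries a methoxymethyl group and not a benzyl group. A hard alkoxymethyl chloride alkylates the vinylogous acid at oxygen, whereas a benzyl halide could also attack the doubly activated carbon. One acid treatment then frees all seven hydroxyls, and no hydrogenation has to be run next to three aryl ketones.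

Remark on ring C: its methoxy group sits on the oxygen between the methyl and the butanoyl group. Direct mono-methylation would take the hydroxyl para to the ketone instead, hence steps 2–4.

Abbreviations: MOM = CH2OCH3; Ar* = 3-acetyl-5-{[3-butanoyl-4-methoxy-2,6-bis(methoxymethoxy)-5-methylphenyl]methyl}-2,4,6-tris(methoxymethoxy)phenyl (the penta-MOM B–C aryl group).

**Route**

Step 1
Reactants: 1 2,4,6-trihydroxytoluene; 2 butanoyl chloride
Product: 3 1-(2,4,6-trihydroxy-3-methylphenyl)butan-1-one
Conditions: AlCl3 (3.5 equiv), PhNO2, 0 °C → 60 °C; ice/aq. HCl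
Reagents that add atoms: none
Why: Friedel–Crafts C-acylation of a phloroglucinol whose two free ring carbons are equivalent, so a single ketone should form, and the acyl group then deactivates the ring towards a second acylation.

Step 2
Reactants: 3 1-(2,4,6-trihydroxy-3-methylphenyl)butan-1-one
Product: 4 1-[2-hydroxy-4,6-bis(methoxymethoxy)-3-methylphenyl]butan-1-one
Conditions: MOMCl (2.1 equiv), i-Pr2NEt (2.5 equiv), CH2Cl2, 0 °C → rt
Reagents that add atoms: chloromethyl methyl ether, COCCl
Why: Williamson-type O-alkylation under weak base should take the non-chelated hydroxyl para to the ketone first and then the less hindered ortho hydroxyl, leaving the hydroxyl wedged between methyl and butanoyl as the hydrogen-bonded phenol (regiochemistry to be confirmed by NOE from the ring hydrogen to both OCH2O groups).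

Step 3
Reactants: 4 1-[2-hydroxy-4,6-bis(methoxymethoxy)-3-methylphenyl]butan-1-one
Product: 5 1-[2-methoxy-4,6-bis(methoxymethoxy)-3-methylphenyl]butan-1-one
Conditions: MeI, K2CO3, DMF, 45 °C
Reagents that add atoms: iodomethane, CI
Why: Williamson O-methylation of the one remaining phenol, forced in a dipolar aprotic solvent, fixes the ring C methoxy group between methyl and butanoyl while the acetals are stable to base.

Step 4
Reactants: 5 1-[2-methoxy-4,6-bis(methoxymethoxy)-3-methylphenyl]butan-1-one
Product: 6 1-(4,6-dihydroxy-2-methoxy-3-methylphenyl)butan-1-one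
Conditions: conc. HCl (cat.), MeOH, 50 °C
Reagents that add atoms: none
Why: Acid-catalysed acetal exchange hands both methoxymethyl groups to methanol as dimethoxymethane, the aryl methyl ether and ketone being inert and the free ring carbon being deactivated by the butanoyl group.

Step 5
Reactants: 6 1-(4,6-dihydroxy-2-methoxy-3-methylphenyl)butan-1-one
Product: 7 1-{3-[(dimethylamino)methyl]-2,4-dihydroxy-6-methoxy-5-methylphenyl}butan-1-one
Conditions: Me2N=CH2+ I− (Eschenmoser's salt, 1.1 equiv), Et3N (1.1 equiv), CH2Cl2, 0 °C → rt
Reagents that add atoms: N,N-dimethylmethylideneammonium iodide, C=[N+](C)C.[I-]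
Why: Mannich aminomethylation at the only free ring carbon, flanked by two hydroxyls, with a preformed iminium salt so that no free formaldehyde is present to build symmetrical methylene-bridged dimers.

Step 6
Reactants: 8 2,4,6-trihydroxyacetophenone
Product: 10 3-acetyl-2,4,6-trihydroxybenzaldehyde, via iminium chloride 9 (not isolated)
Conditions: POCl3 (1.1 equiv), DMF (1.2 equiv), EtOAc, 0 °C → rt; then H2O, 60 °C
Reagents that add atoms: N,N-dimethylformamide, CN(C)C=O; water, O
Why: Vilsmeier–Haack formylation at one of the two equivalent free carbons of the phloroglucinol ring, the iminium salt being hydrolysed on work-up and the doubly acylated product being too deactivated to react again with one equivalent of reagent.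

Step 7
Reactants: 7 1-{3-[(dimethylamino)methyl]-2,4-dihydroxy-6-methoxy-5-methylphenyl}butan-1-one; 10 3-acetyl-2,4,6-trihydroxybenzaldehyde
Product: 12 3-acetyl-5-[(3-butanoyl-2,6-dihydroxy-4-methoxy-5-methylphenyl)methyl]-2,4,6-trihydroxybenzaldehyde, via ortho-quinone methide 11 (not isolated)
Conditions: 10 (1.2 equiv), 1,4-dioxane, 90 °C, N2
Reagents that add atoms: none
Why: Thermal loss of dimethylamine from the phenolic Mannich base gives an ortho-quinone methide that is captured by conjugate (Michael-type) C-alkylation at the single free ring carbon of 10 and rearomatises; each partner offers one reactive carbon, so only the unsymmetrical diarylmethane can form directly.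

Step 8
Reactants: 12 3-acetyl-5-[(3-butanoyl-2,6-dihydroxy-4-methoxy-5-methylphenyl)methyl]-2,4,6-trihydroxybenzaldehyde
Product: 13 Ar*-carbaldehyde (3-acetyl-5-{[3-butanoyl-4-methoxy-2,6-bis(methoxymethoxy)-5-methylphenyl]methyl}-2,4,6-tris(methoxymethoxy)benzaldehyde)
Conditions: NaH (5.5 equiv), MOMCl (6 equiv), DMF, 0 °C → rt
Reagents that add atoms: chloromethyl methyl ether, COCCl
Why: Williamson O-alkylation of all five phenoxides with a hard alkoxymethyl chloride, which reacts at oxygen and not at the fully substituted ring carbons, removes every O–H that could later add to a ketene.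

Step 9
Reactants: 13 Ar*-carbaldehyde; 14 cyclobutane-1,3-dione
Product: 17 3-(methoxymethoxy)-2-(Ar*-methyl)cyclobut-2-en-1-one, via alkylidene dione 15 (not isolated), via hydroxycyclobutenone 16 (not isolated)
Conditions: 14 (1.3 equiv), diethyl 2,6-dimethyl-1,4-dihydropyridine-3,5-dicarboxylate (Hantzsch ester, 1.2 equiv), L-proline (20 mol %), CH2Cl2, rt; then i-Pr2NEt (4 equiv), MOMCl (3 equiv), 0 °C; Et3N-treated silica
Reagents that add atoms: chloromethyl methyl ether, COCCl
Why: Organocatalytic three-component reductive alkylation (proline-mediated Knoevenagel condensation of the very acidic dione, then conjugate hydride transfer from the Hantzsch ester) gives the 2-substituted dione without O- or dialkylation, and O-alkylation of this vinylogous acid in the same flask gives the vinylogous ester before the free acid can attack the acetals on concentration.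

Step 10
Reactants: 18 2-chloro-1,1-dimethoxyethane (chloroacetaldehyde dimethyl acetal)
Product: 20 1-methoxypropyne, via sodium methoxyacetylide 19 (not isolated)
Conditions: NaNH2 (3 equiv), liquid NH3, −33 °C; then MeI (1.0 equiv); cold H2O; distillation
Reagents that add atoms: iodomethane, CI
Why: Two base-induced eliminations (of HCl, then of methanol) convert the chloroacetal into the alkoxyacetylide, which is C-methylated in the same flask (acetylide alkylation), the standard access to 1-alkoxyalk-1-ynes.

Step 11
Reactants: 17 3-(methoxymethoxy)-2-(Ar*-methyl)cyclobut-2-en-1-one; 20 1-methoxypropyne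
Product: 25 3-methoxy-5-(methoxymethoxy)-2-methyl-4-(Ar*-methyl)phenol, via vinylketene 21 (not isolated), via vinylcyclobutenone 22 (not isolated), via dienylketene 23 (not isolated), via cyclohexadienone 24 (not isolated)
Conditions: 20 (5 equiv), toluene (0.1 M), sealed tube, 120 °C (up to 150 °C if 17 persists)
Reagents that add atoms: none
Why: Thermal conrotatory 4π ring opening of 17 gives vinylketene 21, whose ketene carbonyl carbon is attacked by the methyl-bearing (nucleophilic) carbon of ynol ether 20 in a regiospecific [2+2] cycloaddition to give 4-vinylcyclobutenone 22. A second 4π opening cleaves the bond between the carbonyl carbon and the quaternary carbon to give dienylketene 23, which closes ring A by thermal disrotatory 6π electrocyclisation (bond between the ketene carbon and the terminal methylene carbon) to cyclohexadienone 24, and enolisation gives phenol 25. The closest known reaction type is the Danheiser benzannulation of cyclobutenones with heteroatom-substituted alkynes; a 3-alkoxycyclobutenone is a less usual vinylketene source and is expected only to need a higher opening temperature, which the methyl ynol ether tolerates because it has no retro-ene path. No stereocentre survives, the quaternary carbon of 22 being transient and racemic. The one selectivity needed, methoxy next to the bridge-bearing carbon and methyl next to the new hydroxyl, follows from the polarisation of 20, whose oxygen-bearing carbon bonds to the ketene α-carbon that carries the benzylic CH2. With all other oxygens present as ethers there is no O–H to add to either ketene, and the neutral medium leaves the two aryl ketones and the acetals alone.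

Step 12
Reactants: 25 3-methoxy-5-(methoxymethoxy)-2-methyl-4-(Ar*-methyl)phenol
Product: 26 1-{3-[(3-acetyl-5-[(2,4-dihydroxy-6-methoxy-5-methylphenyl)methyl]-2,4,6-trihydroxyphenyl)methyl]-2,4-dihydroxy-6-methoxy-5-methylphenyl}butan-1-one
Conditions: conc. HCl (10 equiv), MeOH (0.01 M), 45 °C, N2
Reagents that add atoms: none
Why: Acid-catalysed acetal exchange removes all six methoxymethyl groups as dimethoxymethane; in dilute methanol the solvent should intercept the methoxymethyl cation far faster than the free carbon of ring A, and the diarylmethane links and methyl ethers are stable to these conditions.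

Step 13
Reactants: 26 the heptaphenol of step 12
Product: 27 CNP0184345.0, 1-{3-[(3-acetyl-5-[(3-butanoyl-2,4-dihydroxy-6-methoxy-5-methylphenyl)methyl]-2,4,6-trihydroxyphenyl)methyl]-2,4-dihydroxy-6-methoxy-5-methylphenyl}butan-1-one
Conditions: butanoic acid (1.5 equiv), BF3·OEt2, 55 °C; then aq. NaOAc/MeOH, 50 °C
Reagents that add atoms: butanoic acid, CCCC(=O)O
Why: Friedel–Crafts C-acylation (with Fries-type O-to-C transfer of any ester formed first) at the only unsubstituted aromatic carbon of the molecule, a phloroglucinol-type position between two hydroxyls of ring A, rings B and C being fully substituted.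

**Compound list**

1 | 2,4,6-trihydroxytoluene | Cc1c(O)cc(O)cc1O | starting material
2 | butanoyl chloride | CCCC(=O)Cl | starting material
3 | 1-(2,4,6-trihydroxy-3-methylphenyl)butan-1-one | CCCC(=O)c1c(O)cc(O)c(C)c1O | intermediate
4 | 1-[2-hydroxy-4,6-bis(methoxymethoxy)-3-methylphenyl]butan-1-one | CCCC(=O)c1c(OCOC)cc(OCOC)c(C)c1O | intermediate
5 | 1-[2-methoxy-4,6-bis(methoxymethoxy)-3-methylphenyl]butan-1-one | CCCC(=O)c1c(OCOC)cc(OCOC)c(C)c1OC | intermediate
6 | 1-(4,6-dihydroxy-2-methoxy-3-methylphenyl)butan-1-one | CCCC(=O)c1c(O)cc(O)c(C)c1OC | intermediate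
7 | 1-{3-[(dimethylamino)methyl]-2,4-dihydroxy-6-methoxy-5-methylphenyl}butan-1-one | CCCC(=O)c1c(O)c(CN(C)C)c(O)c(C)c1OC | intermediate
8 | 2,4,6-trihydroxyacetophenone | CC(=O)c1c(O)cc(O)cc1O | starting material
9 | [(3-acetyl-2,4,6-trihydroxyphenyl)methylidene]dimethylammonium chloride (transient) | CC(=O)c1c(O)cc(O)c(C=[N+](C)C)c1O.[Cl-] | intermediate
10 | 3-acetyl-2,4,6-trihydroxybenzaldehyde | CC(=O)c1c(O)cc(O)c(C=O)c1O | intermediate
11 | 2-butanoyl-5-hydroxy-3-methoxy-4-methyl-6-methylidenecyclohexa-2,4-dien-1-one (ortho-quinone methide of ring C, transient) | C=C1C(=O)C(C(=O)CCC)=C(OC)C(C)=C1O | intermediate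
12 | 3-acetyl-5-[(3-butanoyl-2,6-dihydroxy-4-methoxy-5-methylphenyl)methyl]-2,4,6-trihydroxybenzaldehyde | O=Cc1c(O)c(Cc2c(O)c(C)c(OC)c(C(=O)CCC)c2O)c(O)c(C(C)=O)c1O | intermediate
13 | Ar*-carbaldehyde, 3-acetyl-5-{[3-butanoyl-4-methoxy-2,6-bis(methoxymethoxy)-5-methylphenyl]methyl}-2,4,6-tris(methoxymethoxy)benzaldehyde | O=Cc1c(OCOC)c(Cc2c(OCOC)c(C)c(OC)c(C(=O)CCC)c2OCOC)c(OCOC)c(C(C)=O)c1OCOC | intermediate
14 | cyclobutane-1,3-dione | O=C1CC(=O)C1 | starting material
15 | 2-(Ar*-methylidene)cyclobutane-1,3-dione (transient) | O=C1CC(=O)C1=Cc1c(OCOC)c(Cc2c(OCOC)c(C)c(OC)c(C(=O)CCC)c2OCOC)c(OCOC)c(C(C)=O)c1OCOC | intermediate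
16 | 3-hydroxy-2-(Ar*-methyl)cyclobut-2-en-1-one, enol of the 2-substituted dione (not isolated) | O=C1CC(O)=C1Cc1c(OCOC)c(Cc2c(OCOC)c(C)c(OC)c(C(=O)CCC)c2OCOC)c(OCOC)c(C(C)=O)c1OCOC | intermediate
17 | 3-(methoxymethoxy)-2-(Ar*-methyl)cyclobut-2-en-1-one | O=C1CC(OCOC)=C1Cc1c(OCOC)c(Cc2c(OCOC)c(C)c(OC)c(C(=O)CCC)c2OCOC)c(OCOC)c(C(C)=O)c1OCOC | intermediate
18 | 2-chloro-1,1-dimethoxyethane | COC(CCl)OC | starting material
19 | sodium methoxyacetylide (transient) | [Na+].[C-]#COC | intermediate
20 | 1-methoxypropyne | CC#COC | intermediate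
21 | 2-(Ar*-methyl)-3-(methoxymethoxy)buta-1,3-dien-1-one (vinylketene, transient) | O=C=C(Cc1c(OCOC)c(Cc2c(OCOC)c(C)c(OC)c(C(=O)CCC)c2OCOC)c(OCOC)c(C(C)=O)c1OCOC)C(OCOC)=C | intermediate
22 | 3-methoxy-4-[1-(methoxymethoxy)ethenyl]-2-methyl-4-(Ar*-methyl)cyclobut-2-en-1-one (racemic, transient) | O=C1C(C)=C(OC)C1(Cc1c(OCOC)c(Cc2c(OCOC)c(C)c(OC)c(C(=O)CCC)c2OCOC)c(OCOC)c(C(C)=O)c1OCOC)C(OCOC)=C | intermediate
23 | (3E)-3-methoxy-5-(methoxymethoxy)-2-methyl-4-(Ar*-methyl)hexa-1,3,5-trien-1-one (dienylketene, ketene carbon and alkoxyvinyl group cis, transient) | O=C=C(C)/C(OC)=C(\C(OCOC)=C)Cc1c(OCOC)c(Cc2c(OCOC)c(C)c(OC)c(C(=O)CCC)c2OCOC)c(OCOC)c(C(C)=O)c1OCOC | intermediate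
24 | 3-methoxy-5-(methoxymethoxy)-2-methyl-4-(Ar*-methyl)cyclohexa-2,4-dien-1-one (transient) | O=C1CC(OCOC)=C(Cc2c(OCOC)c(Cc3c(OCOC)c(C)c(OC)c(C(=O)CCC)c3OCOC)c(OCOC)c(C(C)=O)c2OCOC)C(OC)=C1C | intermediate
25 | 3-methoxy-5-(methoxymethoxy)-2-methyl-4-(Ar*-methyl)phenol | COc1c(C)c(O)cc(OCOC)c1Cc1c(OCOC)c(Cc2c(OCOC)c(C)c(OC)c(C(=O)CCC)c2OCOC)c(OCOC)c(C(C)=O)c1OCOC | intermediate
26 | 1-{3-[(3-acetyl-5-[(2,4-dihydroxy-6-methoxy-5-methylphenyl)methyl]-2,4,6-trihydroxyphenyl)methyl]-2,4-dihydroxy-6-methoxy-5-methylphenyl}butan-1-one | COc1c(C)c(O)cc(O)c1Cc1c(O)c(Cc2c(O)c(C)c(OC)c(C(=O)CCC)c2O)c(O)c(C(C)=O)c1O | intermediate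
27 | CNP0184345.0 | CCCC(=O)c1c(O)c(C)c(OC)c(Cc2c(O)c(Cc3c(O)c(C)c(OC)c(C(=O)CCC)c3O)c(O)c(C(C)=O)c2O)c1O | target

**Totals**

Total step count: 13. Longest linear sequence: 11 steps (steps 1–5, 7–9 and 11–13, from 1). The target has no stereocentres.

**Steps most likely to fail**

Step 11 (benzannulation). The donor-stabilised cyclobutenone may open only at temperatures where the vinylketene is captured inside the molecule, by attack of a neighbouring acetal oxygen of ring B with transfer of its methoxymethyl group. The ynol ether may also oligomerise at those temperatures, so that the intermolecular [2+2] never competes. Esterification of the new phenol by a second ketene would be a further drain.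

Fallback: give up the annulation and close the trimer by a second ortho-quinone methide coupling, with ring A made by O-methylation. It sets out from 3, 7 and 8 and comes back to the route at 27.
- Mono-O-methylation of 3 at its non-chelated hydroxyl para to the ketone (Me2SO4, one equivalent, K2CO3, acetone) should give 1-(2,6-dihydroxy-4-methoxy-3-methylphenyl)butan-1-one F1.
- Aminomethylation as in step 5 should give 1-{3-[(dimethylamino)methyl]-2,6-dihydroxy-4-methoxy-5-methylphenyl}butan-1-one F2.
- Separately, heating 7 with an excess of 8 (dioxane, 90 °C) should give the diarylmethane with one free carbon on ring B, 1-{3-[(3-acetyl-2,4,6-trihydroxyphenyl)methyl]-2,4-dihydroxy-6-methoxy-5-methylphenyl}butan-1-one F3.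
- Heating F2 with F3 (dioxane, 90 °C) should form the second methylene bridge and give 27.
- The price is that ring A's methoxy position then depends on the selectivity of an O-methylation, and that the bridges may redistribute.

Step 9 (reductive alkylation with the four-membered dione). The hindered, electron-rich aldehyde may condense slowly while the strained, strongly acidic dione self-condenses. The alkylidene may also take up a second dione before hydride transfer, and the acidic enol may begin to cleave acetals before it is capped.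

Fallback: make the C–C bond by conjugate addition before the phenols are protected. It sets out from 12 (with 14) and comes back to the route at 17.
- Reductive amination of the aldehyde of 12 (Me2NH·HCl, NaBH(OAc)3, THF; the chelated, di-ortho-substituted ketones should not react) should give 1-{3-[(3-acetyl-5-[(dimethylamino)methyl]-2,4,6-trihydroxyphenyl)methyl]-2,4-dihydroxy-6-methoxy-5-methylphenyl}butan-1-one F4.
- Heating F4 with excess 14 (dioxane, 80 °C) should, by loss of dimethylamine and C-selective conjugate addition of the dione, give 2-({3-acetyl-5-[(3-butanoyl-2,6-dihydroxy-4-methoxy-5-methylphenyl)methyl]-2,4,6-trihydroxyphenyl}methyl)-3-hydroxycyclobut-2-en-1-one F5.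
- Exhaustive O-alkylation of F5 (NaH, MOMCl, DMF), phenols and vinylogous acid together, should give 17.

Step 13 (final acylation). In warm BF3·OEt2 the two diarylmethane links of the electron-rich polyphenol may be protonated at a ring carbon and then cleaved or redistributed. The acylation may also stop at phenol esters.

Fallback: a Houben–Hoesch reaction, run cold and unable to O-acylate. It sets out from 26 and comes back to the route at 27.
- Butanenitrile, ZnCl2 and dry HCl in Et2O at 0 °C should give the ketiminium salt 1-{3-[(3-acetyl-5-[(3-butanoyl-2,6-dihydroxy-4-methoxy-5-methylphenyl)methyl]-2,4,6-trihydroxyphenyl)methyl]-2,6-dihydroxy-4-methoxy-5-methylphenyl}butan-1-iminium chloride F6.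
- Hydrolysis of F6 in warm water should give 27.

**Further compounds**

F1 | step 11 | 1-(2,6-dihydroxy-4-methoxy-3-methylphenyl)butan-1-one | CCCC(=O)c1c(O)cc(OC)c(C)c1O
F2 | step 11 | 1-{3-[(dimethylamino)methyl]-2,6-dihydroxy-4-methoxy-5-methylphenyl}butan-1-one | CCCC(=O)c1c(O)c(CN(C)C)c(OC)c(C)c1O
F3 | step 11 | 1-{3-[(3-acetyl-2,4,6-trihydroxyphenyl)methyl]-2,4-dihydroxy-6-methoxy-5-methylphenyl}butan-1-one | CCCC(=O)c1c(O)c(Cc2c(O)cc(O)c(C(C)=O)c2O)c(O)c(C)c1OC
F4 | step 9 | 1-{3-[(3-acetyl-5-[(dimethylamino)methyl]-2,4,6-trihydroxyphenyl)methyl]-2,4-dihydroxy-6-methoxy-5-methylphenyl}butan-1-one | CN(C)Cc1c(O)c(Cc2c(O)c(C)c(OC)c(C(=O)CCC)c2O)c(O)c(C(C)=O)c1O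
F5 | step 9 | 2-({3-acetyl-5-[(3-butanoyl-2,6-dihydroxy-4-methoxy-5-methylphenyl)methyl]-2,4,6-trihydroxyphenyl}methyl)-3-hydroxycyclobut-2-en-1-one | O=C1CC(O)=C1Cc1c(O)c(Cc2c(O)c(C)c(OC)c(C(=O)CCC)c2O)c(O)c(C(C)=O)c1O
F6 | step 13 | 1-{3-[(3-acetyl-5-[(3-butanoyl-2,6-dihydroxy-4-methoxy-5-methylphenyl)methyl]-2,4,6-trihydroxyphenyl)methyl]-2,6-dihydroxy-4-methoxy-5-methylphenyl}butan-1-iminium chloride | CCCC(=[NH2+])c1c(O)c(C)c(OC)c(Cc2c(O)c(Cc3c(O)c(C)c(OC)c(C(=O)CCC)c3O)c(O)c(C(C)=O)c2O)c1O.[Cl-]
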